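The 5,6-dihydro-2H-pyran-2-one ring (O1, C2, C3=C4, C5, C6) hides a homoallylic acrylate: ring carbons C4 and C5 are an allyl residue sitting between the carbinol carbon C6 and the acrylate carbon C3. The route therefore rests on disconnecting C5–C6 and C3=C4 together. One flask operation on an acyclic β-silyloxy aldehyde (C6 as CHO) achieves both: catalytic asymmetric allylation makes C5–C6 and sets C6, the tin alkoxide is acylated by acryloyl chloride, and ring-closing metathesis then makes C3=C4 and closes the lactone. The precursor is an open syn,syn-triol chain, assembled from two epichlorohydrin-derived epoxides on a silyl dithiane linchpin.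

Key step: step 8

Remark: ring atoms are numbered O1, C2 (C=O), C3, C4, C5, C6 and the side chain C1′ to C15′; the three stages of step 8 are assumed to run in one flask without intermediate work-up.

Step 1
Reactants: 1 (S)-epichlorohydrin
Product: 3 (2S)-2-nonyloxirane, via chlorohydrin 2 (not isolated)
Conditions: n-C8H17MgBr, CuI (10 mol%), THF, −40 °C; aq. NH4Cl; crude 2, powdered NaOH, Et2O, rt
Reagents that add atoms: octylmagnesium bromide, CCCCCCCC[Mg]Br
Why: Copper-catalysed Grignard opening of the epoxide at its CH2 terminus and Williamson closure of the chlorohydrin onto the CH2Cl carbon never touch the stereocentre, so the configuration of 1 should pass unchanged into 3.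

Step 2
Reactants: 4 (R)-epichlorohydrin
Product: 6 (2R)-2-(prop-2-en-1-yl)oxirane, via chlorohydrin 5 (not isolated)
Conditions: CH2=CHMgBr, CuI (10 mol%), THF, −60 to −40 °C; aq. NH4Cl; crude 5, powdered NaOH, Et2O, rt; distillation
Reagents that add atoms: vinylmagnesium bromide, C=C[Mg]Br
Why: The same copper-catalysed epoxide opening and Williamson closure as in step 1 should deliver the allyl epoxide with the stereocentre of 4 retained.

Step 3
Reactants: 7 2-(tert-butyldimethylsilyl)-1,3-dithiane; 6 (2R)-2-(prop-2-en-1-yl)oxirane; 3 (2S)-2-nonyloxirane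
Product: 11 (2S)-1-{2-[(2R)-2-[(tert-butyldimethylsilyl)oxy]pent-4-en-1-yl]-1,3-dithian-2-yl}undecan-2-ol, via lithiodithiane 8 (not isolated), via alkoxide 9 (not isolated), via carbanion 10 (not isolated)
Conditions: t-BuLi, Et2O, −78 to −45 °C; 6, −78 to −25 °C; then 3, HMPA, THF, −78 to 0 °C
Reagents that add atoms: none
Why: In this silyl-dithiane linchpin coupling (anion relay), the lithiated dithiane opens 6 at CH2, HMPA triggers a 1,4-Brook rearrangement that moves silicon to oxygen and regenerates a dithiane anion, and that anion opens 3 at CH2, so both carbinol centres come unchanged from the epoxides and only the first alkoxide ends up silylated.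

Step 4
Reactants: 11 (2S)-1-{2-[(2R)-2-[(tert-butyldimethylsilyl)oxy]pent-4-en-1-yl]-1,3-dithian-2-yl}undecan-2-ol
Product: 12 (4R,8S)-4-[(tert-butyldimethylsilyl)oxy]-8-hydroxyheptadec-1-en-6-one
Conditions: MeI, CaCO3, MeCN/H2O (9:1), 45 °C
Reagents that add atoms: water, O
Why: Alkylative dithioacetal hydrolysis, in which S-methylation makes sulfur a leaving group and water captures the thionium ion, should unmask the ketone under buffered neutral conditions that spare the silyl ether, the alkene and the β-hydroxy ketone.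

Step 5
Reactants: 12 (4R,8S)-4-[(tert-butyldimethylsilyl)oxy]-8-hydroxyheptadec-1-en-6-one
Product: 13 (4R,6S,8S)-4-[(tert-butyldimethylsilyl)oxy]heptadec-1-ene-6,8-diol
Conditions: Et2BOMe, THF/MeOH (4:1), −78 °C; NaBH4, −78 °C; then MeOH co-evaporation
Reagents that add atoms: none
Why: In the Narasaka–Prasad reduction the C8 hydroxyl and the ketone are held in a six-membered diethylboron chelate and external hydride adds axially, which should set C6 1,3-syn to C8.

Step 6
Reactants: 13 (4R,6S,8S)-4-[(tert-butyldimethylsilyl)oxy]heptadec-1-ene-6,8-diol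
Product: 14 tert-butyl{[(2R)-1-[(4S,6S)-2,2-dimethyl-6-nonyl-1,3-dioxan-4-yl]pent-4-en-2-yl]oxy}dimethylsilane
Conditions: Me2C(OMe)2, PPTS (cat.), CH2Cl2, rt
Reagents that add atoms: 2,2-dimethoxypropane, COC(C)(C)OC
Why: Acid-catalysed transketalisation should protect the only free 1,3-diol as its acetonide (a chair with both substituents equatorial for the syn diol) without touching the silyl ether.

Step 7
Reactants: 14 tert-butyl{[(2R)-1-[(4S,6S)-2,2-dimethyl-6-nonyl-1,3-dioxan-4-yl]pent-4-en-2-yl]oxy}dimethylsilane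
Product: 16 (3S)-3-[(tert-butyldimethylsilyl)oxy]-4-[(4S,6S)-2,2-dimethyl-6-nonyl-1,3-dioxan-4-yl]butanal, via ozonide 15 (not isolated)
Conditions: O3, CH2Cl2, −78 °C; PPh3, −78 °C to rt; used crude
Reagents that add atoms: ozone, [O-][O+]=O
Why: Ozonolysis (cycloaddition and cycloreversion to the ozonide, then reductive cleavage by PPh3) should excise the terminal CH2 and unveil C6 as the aldehyde without affecting any stereocentre.

Step 8
Reactants: 16 (3S)-3-[(tert-butyldimethylsilyl)oxy]-4-[(4S,6S)-2,2-dimethyl-6-nonyl-1,3-dioxan-4-yl]butanal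
Product: 19 (6S)-6-{(2S)-2-[(tert-butyldimethylsilyl)oxy]-3-[(4S,6S)-2,2-dimethyl-6-nonyl-1,3-dioxan-4-yl]propyl}-5,6-dihydro-2H-pyran-2-one, via stannyl ether 17 (not isolated), via acrylate 18 (not isolated)
Conditions: (S)-BINOL (20 mol%), Ti(OiPr)4 (10 mol%), 4 Å MS, CH2=CHCH2SnBu3 (1.2 equiv), CH2Cl2, −20 °C, 60 h; CH2=CHCOCl (2 equiv), 0 °C to rt; dilution with CH2Cl2 to 5 mM, second-generation Grubbs catalyst (H2IMes)(PCy3)Cl2Ru=CHPh (5 mol%), 40 °C
Reagents that add atoms: allyltributylstannane, C=CC[Sn](CCCC)(CCCC)CCCC; acryloyl chloride, C=CC(Cl)=O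
Why: The BINOL–titanium Lewis acid activates the aldehyde and allyltributylstannane transfers its allyl group through an open transition state to the si face of C6 (Keck asymmetric allylation), which makes C5–C6 and leaves the product as a tributylstannyl ether whose nucleophilic Sn–O bond is then acylated by acryloyl chloride with release of Bu3SnCl. The ruthenium alkylidene next engages the terminal olefin of the acrylate, and ring-closing metathesis onto the acrylate double bond forms C3=C4 and expels ethylene. The six-membered lactone is thus closed by intramolecular olefin metathesis between C3 and C4, and the ring allows only the cis double bond. The new stereocentre C6 is set by the (S)-BINOL catalyst, and the intrinsic 1,3-anti preference of a β-silyloxy aldehyde in an open transition state should point the same way. Chemoselectivity is secured because O1 is the only unprotected oxygen when the acyl chloride arrives, and high dilution favours ring closure over cross-metathesis, while cross-metathesis adducts with residual allylstannane can still cyclise to the same lactone. The closest known reaction types are the stepwise asymmetric allylation, acryloylation and acrylate ring-closing metathesis, a metathesis known to tolerate titanium isopropoxide.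

Step 9
Reactants: 19 (6S)-6-{(2S)-2-[(tert-butyldimethylsilyl)oxy]-3-[(4S,6S)-2,2-dimethyl-6-nonyl-1,3-dioxan-4-yl]propyl}-5,6-dihydro-2H-pyran-2-one
Product: 20 (6S)-6-[(2S,4S,6S)-2,4,6-trihydroxypentadecyl]-5,6-dihydro-2H-pyran-2-one
Conditions: 2 M aq. HCl/THF (1:3), rt
Reagents that add atoms: none
Why: Aqueous acid should hydrolyse the acetonide and cleave the secondary silyl ether in one operation (acetal hydrolysis and protodesilylation) without touching a stereocentre, the unsaturated δ-lactone being the stable form under aqueous acid.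

Compound list
1 | (S)-epichlorohydrin, (2S)-2-(chloromethyl)oxirane | ClC[C@@H]1CO1 | starting material
2 | (2S)-1-chloroundecan-2-ol | ClC[C@@H](O)CCCCCCCCC | intermediate
3 | (2S)-2-nonyloxirane | CCCCCCCCC[C@H]1CO1 | intermediate
4 | (R)-epichlorohydrin, (2R)-2-(chloromethyl)oxirane | ClC[C@H]1CO1 | starting material
5 | (2R)-1-chloropent-4-en-2-ol | ClC[C@H](O)CC=C | intermediate
6 | (2R)-2-(prop-2-en-1-yl)oxirane | C=CC[C@@H]1CO1 | intermediate
7 | 2-(tert-butyldimethylsilyl)-1,3-dithiane | CC(C)(C)[Si](C)(C)C1SCCCS1 | starting material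
8 | [2-(tert-butyldimethylsilyl)-1,3-dithian-2-yl]lithium | [Li]C1(SCCCS1)[Si](C)(C)C(C)(C)C | intermediate
9 | lithium (2R)-1-[2-(tert-butyldimethylsilyl)-1,3-dithian-2-yl]pent-4-en-2-olate | C=CC[C@@H](O[Li])CC1(SCCCS1)[Si](C)(C)C(C)(C)C | intermediate
10 | {2-[(2R)-2-[(tert-butyldimethylsilyl)oxy]pent-4-en-1-yl]-1,3-dithian-2-yl}lithium | C=CC[C@@H](O[Si](C)(C)C(C)(C)C)CC1([Li])SCCCS1 | intermediate
11 | (2S)-1-{2-[(2R)-2-[(tert-butyldimethylsilyl)oxy]pent-4-en-1-yl]-1,3-dithian-2-yl}undecan-2-ol | CCCCCCCCC[C@H](O)CC1(SCCCS1)C[C@H](O[Si](C)(C)C(C)(C)C)CC=C | intermediate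
12 | (4R,8S)-4-[(tert-butyldimethylsilyl)oxy]-8-hydroxyheptadec-1-en-6-one | CCCCCCCCC[C@H](O)CC(=O)C[C@H](O[Si](C)(C)C(C)(C)C)CC=C | intermediate
13 | (4R,6S,8S)-4-[(tert-butyldimethylsilyl)oxy]heptadec-1-ene-6,8-diol | CCCCCCCCC[C@H](O)C[C@H](O)C[C@H](O[Si](C)(C)C(C)(C)C)CC=C | intermediate
14 | tert-butyl{[(2R)-1-[(4S,6S)-2,2-dimethyl-6-nonyl-1,3-dioxan-4-yl]pent-4-en-2-yl]oxy}dimethylsilane | CCCCCCCCC[C@H]1C[C@@H](C[C@H](O[Si](C)(C)C(C)(C)C)CC=C)OC(C)(C)O1 | intermediate
15 | ozonide of 14 (3-substituted 1,2,4-trioxolane, mixture at the trioxolane carbon) | CCCCCCCCC[C@H]1C[C@@H](C[C@H](O[Si](C)(C)C(C)(C)C)CC2OCOO2)OC(C)(C)O1 | intermediate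
16 | (3S)-3-[(tert-butyldimethylsilyl)oxy]-4-[(4S,6S)-2,2-dimethyl-6-nonyl-1,3-dioxan-4-yl]butanal | CCCCCCCCC[C@H]1C[C@@H](C[C@H](O[Si](C)(C)C(C)(C)C)CC=O)OC(C)(C)O1 | intermediate
17 | tributyl{[(4S,6S)-6-[(tert-butyldimethylsilyl)oxy]-7-[(4S,6S)-2,2-dimethyl-6-nonyl-1,3-dioxan-4-yl]hept-1-en-4-yl]oxy}stannane | CCCCCCCCC[C@H]1C[C@@H](C[C@H](O[Si](C)(C)C(C)(C)C)C[C@@H](O[Sn](CCCC)(CCCC)CCCC)CC=C)OC(C)(C)O1 | intermediate
18 | (4S,6S)-6-[(tert-butyldimethylsilyl)oxy]-7-[(4S,6S)-2,2-dimethyl-6-nonyl-1,3-dioxan-4-yl]hept-1-en-4-yl prop-2-enoate | CCCCCCCCC[C@H]1C[C@@H](C[C@H](O[Si](C)(C)C(C)(C)C)C[C@@H](OC(=O)C=C)CC=C)OC(C)(C)O1 | intermediate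
19 | (6S)-6-{(2S)-2-[(tert-butyldimethylsilyl)oxy]-3-[(4S,6S)-2,2-dimethyl-6-nonyl-1,3-dioxan-4-yl]propyl}-5,6-dihydro-2H-pyran-2-one | CCCCCCCCC[C@H]1C[C@@H](C[C@H](O[Si](C)(C)C(C)(C)C)C[C@@H]2CC=CC(=O)O2)OC(C)(C)O1 | intermediate
20 | (6S)-6-[(2S,4S,6S)-2,4,6-trihydroxypentadecyl]-5,6-dihydro-2H-pyran-2-one | CCCCCCCCC[C@H](O)C[C@H](O)C[C@H](O)C[C@@H]1CC=CC(=O)O1 | target

Total steps: 9. Longest linear sequence: 8 (steps 2 to 9, or step 1 and steps 3 to 9).

Steps most likely to fail

Step 8. The one-flask sequence may break down through incomplete acylation of the tin alkoxide or through decay of the ruthenium carbene in the presence of tin and titanium residues, and a catalyst–substrate mismatch would erode facial selectivity at C6. The fallback gives up the one-flask design and uses a stoichiometric chiral reagent with isolation. It sets out from 16: (−)-B-allyldiisopinocampheylborane (Et2O, −78 °C, then NaOH/H2O2) should attack the si face and give (4S,6R)-6-[(tert-butyldimethylsilyl)oxy]-7-[(4S,6S)-2,2-dimethyl-6-nonyl-1,3-dioxan-4-yl]hept-1-en-4-ol F1. Esterification of this alcohol (acryloyl chloride, Et3N, DMAP) gives purified acrylate 18, which is cyclised separately with the second-generation Grubbs catalyst and Ti(OiPr)4 in dilute CH2Cl2; the fallback returns to the route at 19.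

Step 3. Premature or incomplete silyl migration would give mono-adducts and symmetrical bis-adducts instead of the unsymmetrical product. The fallback avoids the Brook relay and sets out from 6: 1,3-dithiane is lithiated (n-BuLi, THF, −30 °C) and opened with 6 to give (2R)-1-(1,3-dithian-2-yl)pent-4-en-2-ol F2. Silylation (TBSCl, imidazole, DMF) gives tert-butyl{[(2R)-1-(1,3-dithian-2-yl)pent-4-en-2-yl]oxy}dimethylsilane F3, which is deprotonated (t-BuLi, HMPA/THF, −78 °C) and alkylated with 3; the fallback returns to the route at 11.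

Step 9. Acid may hydrolyse the unsaturated lactone, or promote conjugate addition of water or a freed hydroxyl, before the acetonide has gone. The fallback changes the protecting-group plan to all-silyl with a fluoride end game and sets out from 13. Silylation (TBSOTf, 2,6-lutidine) gives (4R,6S,8S)-4,6,8-tris[(tert-butyldimethylsilyl)oxy]heptadec-1-ene F4, and ozonolysis (O3, then PPh3) through the ozonide F5 gives (3S,5S,7S)-3,5,7-tris[(tert-butyldimethylsilyl)oxy]hexadecanal F6. The one-flask sequence of step 8 then leads through the tributylstannyl ether F7 and the acrylate F8 to (6S)-6-{(2R,4S,6S)-2,4,6-tris[(tert-butyldimethylsilyl)oxy]pentadecyl}-5,6-dihydro-2H-pyran-2-one F9. HF·pyridine in THF/pyridine removes the three silyl groups under buffered non-aqueous conditions; the fallback returns to the route at 20.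

Further compounds
F1 | step 8 | (4S,6R)-6-[(tert-butyldimethylsilyl)oxy]-7-[(4S,6S)-2,2-dimethyl-6-nonyl-1,3-dioxan-4-yl]hept-1-en-4-ol | CCCCCCCCC[C@H]1C[C@@H](C[C@H](O[Si](C)(C)C(C)(C)C)C[C@@H](O)CC=C)OC(C)(C)O1
F2 | step 3 | (2R)-1-(1,3-dithian-2-yl)pent-4-en-2-ol | C=CC[C@@H](O)CC1SCCCS1
F3 | step 3 | tert-butyl{[(2R)-1-(1,3-dithian-2-yl)pent-4-en-2-yl]oxy}dimethylsilane | C=CC[C@@H](O[Si](C)(C)C(C)(C)C)CC1SCCCS1
F4 | step 9 | (4R,6S,8S)-4,6,8-tris[(tert-butyldimethylsilyl)oxy]heptadec-1-ene | CCCCCCCCC[C@H](O[Si](C)(C)C(C)(C)C)C[C@H](O[Si](C)(C)C(C)(C)C)C[C@H](O[Si](C)(C)C(C)(C)C)CC=C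
F5 | step 9 | ozonide of F4 (3-substituted 1,2,4-trioxolane, mixture at the trioxolane carbon) | CCCCCCCCC[C@H](O[Si](C)(C)C(C)(C)C)C[C@H](O[Si](C)(C)C(C)(C)C)C[C@H](O[Si](C)(C)C(C)(C)C)CC1OCOO1
F6 | step 9 | (3S,5S,7S)-3,5,7-tris[(tert-butyldimethylsilyl)oxy]hexadecanal | CCCCCCCCC[C@H](O[Si](C)(C)C(C)(C)C)C[C@H](O[Si](C)(C)C(C)(C)C)C[C@H](O[Si](C)(C)C(C)(C)C)CC=O
F7 | step 9 | tributyl{[(4S,6S,8S,10S)-6,8,10-tris[(tert-butyldimethylsilyl)oxy]nonadec-1-en-4-yl]oxy}stannane | CCCCCCCCC[C@H](O[Si](C)(C)C(C)(C)C)C[C@H](O[Si](C)(C)C(C)(C)C)C[C@H](O[Si](C)(C)C(C)(C)C)C[C@@H](O[Sn](CCCC)(CCCC)CCCC)CC=C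
F8 | step 9 | (4S,6R,8S,10S)-6,8,10-tris[(tert-butyldimethylsilyl)oxy]nonadec-1-en-4-yl prop-2-enoate | CCCCCCCCC[C@H](O[Si](C)(C)C(C)(C)C)C[C@H](O[Si](C)(C)C(C)(C)C)C[C@H](O[Si](C)(C)C(C)(C)C)C[C@@H](OC(=O)C=C)CC=C
F9 | step 9 | (6S)-6-{(2R,4S,6S)-2,4,6-tris[(tert-butyldimethylsilyl)oxy]pentadecyl}-5,6-dihydro-2H-pyran-2-one | CCCCCCCCC[C@H](O[Si](C)(C)C(C)(C)C)C[C@H](O[Si](C)(C)C(C)(C)C)C[C@H](O[Si](C)(C)C(C)(C)C)C[C@@H]1CC=CC(=O)O1
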